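## Retrosynthetic overview

1. Target numbering and rings: ring A (cyclobutane) = C1 (bears the decenyl chain), C2, C7, C8; ring B (cyclohexene) = C2–C3=C4–C5–C6–C7; ring C (cyclopentane) = C6–C7–C8–C9–C10; ring D (cyclohexene) = C5–C6–C10–C11=C12–C13 (C13 bears CO2Me).
2. Last disconnection: rings C and A together (bonds C7–C8 and C1–C2) by an intramolecular [2+2] photocycloaddition of a ring-B 1,3-diene (C7=C2–C3=C4) with the (E)-C8=C1 alkene of the chain on C10.
3. The C13 ester and the C11=C12 alkene come from an allylsilane (Si on C11, alkene C12=C13) by anti-SE2' carbamoylation; the ring-B diene comes from a C7 ketone through its dienyl triflate.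
4. Key disconnection: C5–C6 and C10–C11 by a catalytic enantioselective intramolecular Diels–Alder reaction of an acyclic, achiral trienone (diene C5=C13–C12=C11–SiMe3, dienophile (E)-C6=C10, tether C4=C3–C2–C7(=O)), closing rings D and B at once. Enabling feature: C7, the CH shared by rings A, B and C, is bonded to C6, so at the ketone level it activates the dienophile from inside the tether; the anti relation of H-6 and H-10 demands an acyclic (E)-C6=C10, so ring C is closed only afterwards.
5. The trienone is assembled linearly from dec-9-yn-1-ol, methyl 4-bromocrotonate, propargyl bromide and a silyl dienyl iodide (fragment 1); ring order: D + B, then C + A.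

Key step: step 12

Assumption: the (S)-configured oxazaborolidinium catalyst is taken to shield the enone face that leads to 20; should the sense of induction be opposite, the equally available (R)-catalyst would be used with no other change.

Atom numbers in the Why lines are the target numbers defined above.

## Route

Step 1
Reactants: 1 (E)-1,2-bis(tributylstannyl)ethene; 2 (E)-(2-bromovinyl)trimethylsilane
Product: 3 tributyl[(1E,3E)-4-(trimethylsilyl)buta-1,3-dien-1-yl]stannane
Conditions: 1 (3 equiv), Pd(PPh3)4 (5 mol %), toluene, 90 °C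
Reagents that add atoms: none
Why: Stille coupling of the vinyl bromide with one C–Sn bond of the distannane, used in excess to suppress double coupling, proceeds with retention at both alkenes and should give the (1E,3E)-diene.

Step 2
Reactants: 3 tributyl[(1E,3E)-4-(trimethylsilyl)buta-1,3-dien-1-yl]stannane
Product: 4 [(1E,3E)-4-iodobuta-1,3-dien-1-yl]trimethylsilane (fragment 1)
Conditions: I2 (1.05 equiv), CH2Cl2, 0 °C
Reagents that add atoms: iodine, II
Why: Iododestannylation is an ipso substitution with retention of alkene geometry and is far faster at the C–Sn than at the C–Si bond, so the vinylsilane should survive.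

Step 3
Reactants: 5 dec-9-yn-1-ol
Product: 6 dec-9-ynal
Conditions: Dess–Martin periodinane (1.2 equiv), CH2Cl2, 0 °C → rt
Reagents that add atoms: none
Why: Dess–Martin oxidation takes the primary alcohol to the aldehyde without over-oxidation and does not touch the terminal alkyne.

Step 4
Reactants: 6 dec-9-ynal; 7 5-(ethylsulfonyl)-1-phenyl-1H-tetrazole
Product: 8 (E)-dodec-10-en-1-yne
Conditions: 7, KN(SiMe3)2 (1.05 equiv), DME, −60 °C; then 6, −60 °C → rt
Reagents that add atoms: none
Why: Julia–Kocienski olefination of an unbranched aldehyde with a 1-phenyltetrazolyl sulfone and a potassium amide in DME is E-selective (anti addition, Smiles rearrangement, anti elimination), and premetalation of the sulfone keeps the base away from the alkyne C–H.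

Step 5
Reactants: 8 (E)-dodec-10-en-1-yne; 9 methyl (E)-4-bromobut-2-enoate
Product: 11 methyl (2E,5E,14E)-hexadeca-2,5,14-trienoate, via alkenylzirconocene chloride 10 (not isolated)
Conditions: Cp2Zr(H)Cl (1.1 equiv), THF, rt; then 9, Pd(PPh3)4 (5 mol %), 0 °C → rt
Reagents that add atoms: none
Why: syn-Hydrozirconation of the terminal alkyne, faster than that of the internal alkene, gives the (E)-alkenylzirconium, and its palladium-catalysed coupling with the allylic bromide (Negishi-type alkenyl–allyl coupling through a π-allyl complex) should join it to the allyl terminus remote from the ester with all alkenes remaining E.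

Step 6
Reactants: 11 methyl (2E,5E,14E)-hexadeca-2,5,14-trienoate
Product: 12 (2E,5E,14E)-hexadeca-2,5,14-trien-1-ol
Conditions: i-Bu2AlH (2.2 equiv), CH2Cl2, −78 °C; Rochelle salt work-up
Reagents that add atoms: none
Why: DIBAL-H reduces the conjugated ester in 1,2-fashion to the allylic alcohol at low temperature without migration of the skipped alkenes.

Step 7
Reactants: 12 (2E,5E,14E)-hexadeca-2,5,14-trien-1-ol
Product: 13 (2E,5E,14E)-hexadeca-2,5,14-trienal
Conditions: activated MnO2 (15 equiv), CH2Cl2, rt
Reagents that add atoms: none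
Why: MnO2 oxidises only allylic alcohols and is neutral, so the skipped 5,6-alkene should not move into conjugation.

Step 8
Reactants: 13 (2E,5E,14E)-hexadeca-2,5,14-trienal; 14 3-bromoprop-1-yne
Product: 16 (5E,8E,17E)-nonadeca-5,8,17-trien-1-yn-4-ol (racemic), via allenylzinc bromide 15 (not isolated)
Conditions: Zn dust (2 equiv), 14 (1.5 equiv), THF, 0 °C; aqueous work-up
Reagents that add atoms: none
Why: Barbier reaction in which the allenylzinc reagent adds to the aldehyde carbonyl through a cyclic SE2' transition state to give the homopropargylic alcohol; the new carbinol centre need not be controlled because it becomes the ketone carbon in step 11.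

Step 9
Reactants: 16 (5E,8E,17E)-nonadeca-5,8,17-trien-1-yn-4-ol; 4 [(1E,3E)-4-iodobuta-1,3-dien-1-yl]trimethylsilane
Product: 17 (1E,3E,9E,12E,21E)-1-(trimethylsilyl)tricosa-1,3,9,12,21-pentaen-5-yn-8-ol (racemic)
Conditions: Pd(PPh3)2Cl2 (3 mol %), CuI (6 mol %), Et3N, THF, rt
Reagents that add atoms: none
Why: Sonogashira coupling joins the terminal alkyne to the dienyl iodide with retention of the E,E geometry and tolerates the free alcohol and the vinylsilane.

Step 10
Reactants: 17 (1E,3E,9E,12E,21E)-1-(trimethylsilyl)tricosa-1,3,9,12,21-pentaen-5-yn-8-ol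
Product: 18 (1E,3E,5Z,9E,12E,21E)-1-(trimethylsilyl)tricosa-1,3,5,9,12,21-hexaen-8-ol (racemic)
Conditions: Zn dust activated with Cu(OAc)2 and AgNO3, MeOH–H2O 1:1, rt, dark
Reagents that add atoms: none
Why: Zinc activated by copper and silver reduces only the alkyne that is conjugated to the diene, by syn delivery of two hydrogens from the protic medium, which should give the 5Z alkene without over-reduction.

Step 11
Reactants: 18 (1E,3E,5Z,9E,12E,21E)-1-(trimethylsilyl)tricosa-1,3,5,9,12,21-hexaen-8-ol
Product: 19 (1E,3E,5Z,9E,12E,21E)-1-(trimethylsilyl)tricosa-1,3,5,9,12,21-hexaen-8-one (achiral trienone)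
Conditions: Dess–Martin periodinane (1.3 equiv), NaHCO3 (5 equiv), CH2Cl2, 0 °C; cold filtration, used at once
Reagents that add atoms: none
Why: Bicarbonate-buffered Dess–Martin oxidation gives the enone under non-enolising conditions, so the methylene between the ketone and the Z-triene (C2) should not be isomerised.

Step 12
Reactants: 19 (1E,3E,5Z,9E,12E,21E)-1-(trimethylsilyl)tricosa-1,3,5,9,12,21-hexaen-8-one
Product: 20 cis-fused 8-[(2E,11E)-trideca-2,11-dien-1-yl]-7-(trimethylsilyl)-4a,7,8,8a-tetrahydronaphthalen-1(2H)-one
Conditions: (S)-B-(o-tolyl) oxazaborolidine from (S)-α,α-diphenylprolinol (20 mol %), Tf2NH (18 mol %), CH2Cl2, −78 → −40 °C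
Reagents that add atoms: none
Why: The cationic boron Lewis acid binds the C7 ketone of the (E)-enone and lowers its LUMO, and the tethered (1E,3E)-dienylsilane then adds in a concerted, asynchronous, normal-demand [4+2] cycloaddition that forms C5–C6 and C10–C11; the closest known reaction types are the oxazaborolidinium-catalysed Diels–Alder reactions of acyclic enones and the intramolecular Diels–Alder reactions of 1,7,9-decatrien-3-ones. Ring D closes by the suprafacial [4+2] union itself, and ring B closes as the fused six-membered ring spanned by the four-atom tether C4=C3–C2–C7 (type 1 mode), whose Z alkene holds the diene terminus C5 next to C6. The cis B/D fusion (H-5 and H-6 cis) should follow from the endo placement of the coordinated tether carbonyl under the diene, the anti relation of H-6 and H-10 from the E geometry of the C6=C10 dienophile, and the C11 configuration (silicon cis to C4 on ring D) from the E geometry of the vinylsilane terminus. The absolute sense is set by the catalyst, whose aryl groups shield one face of the bound s-trans enone. The step needs π-facial, endo and periselectivity: the first comes from the catalyst, the second from carbonyl coordination and the short tether, and the third is inherent, because union of the enone with the inner C3=C4/C5=C13 diene would create a four-membered ring and the chain alkenes are unactivated. The E geometry of C5=C13 excludes a competing 6π electrocyclisation of the triene, and the low temperature excludes the 1,5-hydrogen shift of the Z-diene.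

Step 13
Reactants: 20 cis-fused bicyclic ketone
Product: 21 8-[(2E,11E)-trideca-2,11-dien-1-yl]-7-(trimethylsilyl)-4a,7,8,8a-tetrahydronaphthalen-1-yl trifluoromethanesulfonate
Conditions: KN(SiMe3)2 (1.05 equiv), THF, −78 °C; then PhNTf2 (1.1 equiv), −78 → 0 °C
Reagents that add atoms: N-phenylbis(trifluoromethanesulfonimide), O=S(=O)(N(c1ccccc1)S(=O)(=O)C(F)(F)F)C(F)(F)F
Why: The potassium amide removes a C2 proton (alpha to the ketone and allylic, far more acidic than the ring-fusion H-6), and O-sulfonylation of the extended dienolate should give the C7=C2–C3=C4 dienyl triflate (enol triflate formation) without epimerising C6.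

Step 14
Reactants: 21 dienyl triflate
Product: 23 4-[(2E,11E)-trideca-2,11-dien-1-yl]-5-(trifluoromethanesulfonyloxy)-1,4,4a,8a-tetrahydronaphthalene-1-carboxamide, via N-chlorosulfonyl-N-silyl amide 22 (not isolated)
Conditions: ClSO2NCO (1.1 equiv), CH2Cl2, −78 → −20 °C; then aq Na2SO3 (excess), 0 °C
Reagents that add atoms: chlorosulfonyl isocyanate, O=C=NS(=O)(=O)Cl
Why: anti-SE2' reaction of the allylsilane with the isocyanate, in which the electrophilic carbon bonds to C13 on the face opposite the C11–Si bond (also the convex face) and the silyl group is lost with shift of the alkene to C11=C12, should set C13 with the carbonyl group cis to H-5 and trans to C4 before sulfite removes the chlorosulfonyl group.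

Step 15
Reactants: 23 primary amide
Product: 25 methyl 4-[(2E,11E)-trideca-2,11-dien-1-yl]-5-(trifluoromethanesulfonyloxy)-1,4,4a,8a-tetrahydronaphthalene-1-carboxylate, via methyl imidate tetrafluoroborate 24 (not isolated)
Conditions: Me3OBF4 (1.2 equiv), CH2Cl2, rt; then H2O, rt
Reagents that add atoms: trimethyloxonium tetrafluoroborate, C[O+](C)C.F[B-](F)(F)F; water, O
Why: O-Methylation of the primary amide and hydrolysis of the imidate salt at mildly acidic pH give the methyl ester without base, so the alpha stereocentre of the beta,gamma-unsaturated ester (C13) should be neither epimerised nor drawn into conjugation.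

Step 16
Reactants: 25 ester dienyl triflate
Product: 26 methyl 4-[(2E,11E)-trideca-2,11-dien-1-yl]-1,4,4a,8a-tetrahydronaphthalene-1-carboxylate
Conditions: Pd(PPh3)4 (5 mol %), LiCl (3 equiv), n-Bu3SnH (1.3 equiv, slow addition), THF, 25 → 50 °C
Reagents that add atoms: none
Why: Zerovalent palladium inserts into the dienyl C–OTf bond, chloride makes the complex neutral, and fast Sn–H transmetalation with C–H reductive elimination (palladium-catalysed tin hydride reduction of an enol triflate) should replace OTf by H faster than the pendant alkene can insert, leaving the cyclohexa-1,3-diene and all stereocentres intact.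

Step 17
Reactants: 26 bicyclic triene ester
Product: 27 target, methyl ester of the tetracycle with (E)-dec-8-enyl at C1 and CO2Me at C13
Conditions: [Ir(dF(CF3)ppy)2(dtbbpy)]PF6 (1 mol %), degassed MeCN (0.01 M), blue LEDs (450 nm), 25 °C
Reagents that add atoms: none
Why: Triplet energy transfer from the excited iridium complex reaches only the cyclohexa-1,3-diene, whose terminus C7 adds 5-exo to C8 of the chain alkene before the 1,4-biradical closes C2–C1 (intramolecular [2+2] photocycloaddition of a 1,3-diene with a tethered alkene); the three-atom tether forces rings C and A to form cis on the face of ring B that carries C10 (setting C7, C2 and C8), and C1 should close with the chain exo, as the E alkene and the convex face both dictate.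

## Compound list

1 | (E)-1,2-bis(tributylstannyl)ethene | CCCC[Sn](CCCC)(CCCC)/C=C/[Sn](CCCC)(CCCC)CCCC | starting material
2 | (E)-(2-bromovinyl)trimethylsilane | C[Si](C)(C)/C=C/Br | starting material
3 | tributyl[(1E,3E)-4-(trimethylsilyl)buta-1,3-dien-1-yl]stannane | CCCC[Sn](CCCC)(CCCC)/C=C/C=C/[Si](C)(C)C | intermediate
4 | [(1E,3E)-4-iodobuta-1,3-dien-1-yl]trimethylsilane | C[Si](C)(C)/C=C/C=C/I | intermediate
5 | dec-9-yn-1-ol | OCCCCCCCCC#C | starting material
6 | dec-9-ynal | O=CCCCCCCCC#C | intermediate
7 | 5-(ethylsulfonyl)-1-phenyl-1H-tetrazole | CCS(=O)(=O)c1nnnn1-c1ccccc1 | starting material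
8 | (E)-dodec-10-en-1-yne | C/C=C/CCCCCCCC#C | intermediate
9 | methyl (E)-4-bromobut-2-enoate | COC(=O)/C=C/CBr | starting material
10 | chloro[(1E,10E)-dodeca-1,10-dien-1-yl]zirconocene | C/C=C/CCCCCCC/C=C/[Zr](Cl)(C1C=CC=C1)C1C=CC=C1 | intermediate
11 | methyl (2E,5E,14E)-hexadeca-2,5,14-trienoate | C/C=C/CCCCCCC/C=C/C/C=C/C(=O)OC | intermediate
12 | (2E,5E,14E)-hexadeca-2,5,14-trien-1-ol | C/C=C/CCCCCCC/C=C/C/C=C/CO | intermediate
13 | (2E,5E,14E)-hexadeca-2,5,14-trienal | C/C=C/CCCCCCC/C=C/C/C=C/C=O | intermediate
14 | 3-bromoprop-1-yne | C#CCBr | starting material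
15 | allenylzinc bromide | C=C=C[Zn]Br | intermediate
16 | (5E,8E,17E)-nonadeca-5,8,17-trien-1-yn-4-ol, racemic | C/C=C/CCCCCCC/C=C/C/C=C/C(O)CC#C | intermediate
17 | (1E,3E,9E,12E,21E)-1-(trimethylsilyl)tricosa-1,3,9,12,21-pentaen-5-yn-8-ol, racemic | C/C=C/CCCCCCC/C=C/C/C=C/C(O)CC#C/C=C/C=C/[Si](C)(C)C | intermediate
18 | (1E,3E,5Z,9E,12E,21E)-1-(trimethylsilyl)tricosa-1,3,5,9,12,21-hexaen-8-ol, racemic | C/C=C/CCCCCCC/C=C/C/C=C/C(O)C/C=C\C=C\C=C\[Si](C)(C)C | intermediate
19 | (1E,3E,5Z,9E,12E,21E)-1-(trimethylsilyl)tricosa-1,3,5,9,12,21-hexaen-8-one | C/C=C/CCCCCCC/C=C/C/C=C/C(=O)C/C=C\C=C\C=C\[Si](C)(C)C | intermediate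
20 | 8-[(2E,11E)-trideca-2,11-dien-1-yl]-7-(trimethylsilyl)-4a,7,8,8a-tetrahydronaphthalen-1(2H)-one; H-4a/H-8a cis, H-8 anti to H-8a, silyl group trans to the C8 chain | C/C=C/CCCCCCC/C=C/C[C@H]1[C@H]([Si](C)(C)C)C=C[C@@H]2C=CCC(=O)[C@H]12 | intermediate
21 | 8-[(2E,11E)-trideca-2,11-dien-1-yl]-7-(trimethylsilyl)-4a,7,8,8a-tetrahydronaphthalen-1-yl trifluoromethanesulfonate; configuration as in 20 | C/C=C/CCCCCCC/C=C/C[C@H]1[C@H]([Si](C)(C)C)C=C[C@@H]2C=CC=C(OS(=O)(=O)C(F)(F)F)[C@H]12 | intermediate
22 | N-chlorosulfonyl-N-trimethylsilyl derivative of amide 23 | C/C=C/CCCCCCC/C=C/C[C@H]1C=C[C@@H](C(=O)N([Si](C)(C)C)S(=O)(=O)Cl)[C@@H]2C=CC=C(OS(=O)(=O)C(F)(F)F)[C@H]12 | intermediate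
23 | 4-[(2E,11E)-trideca-2,11-dien-1-yl]-5-(trifluoromethanesulfonyloxy)-1,4,4a,8a-tetrahydronaphthalene-1-carboxamide; H-4a/H-8a cis, H-4 anti to H-4a, carboxamide cis to the C4 chain and to H-8a | C/C=C/CCCCCCC/C=C/C[C@H]1C=C[C@@H](C(N)=O)[C@@H]2C=CC=C(OS(=O)(=O)C(F)(F)F)[C@H]12 | intermediate
24 | methyl imidate tetrafluoroborate of 23 | C/C=C/CCCCCCC/C=C/C[C@H]1C=C[C@@H](C(=[NH2+])OC)[C@@H]2C=CC=C(OS(=O)(=O)C(F)(F)F)[C@H]12.F[B-](F)(F)F | intermediate
25 | methyl 4-[(2E,11E)-trideca-2,11-dien-1-yl]-5-(trifluoromethanesulfonyloxy)-1,4,4a,8a-tetrahydronaphthalene-1-carboxylate; configuration as in 23 | C/C=C/CCCCCCC/C=C/C[C@H]1C=C[C@@H](C(=O)OC)[C@@H]2C=CC=C(OS(=O)(=O)C(F)(F)F)[C@H]12 | intermediate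
26 | methyl 4-[(2E,11E)-trideca-2,11-dien-1-yl]-1,4,4a,8a-tetrahydronaphthalene-1-carboxylate; configuration as in 23 | C/C=C/CCCCCCC/C=C/C[C@H]1C=C[C@@H](C(=O)OC)[C@@H]2C=CC=C[C@H]12 | intermediate
27 | target: tetracyclic methyl ester (rings A–D), (E)-dec-8-enyl at C1 exo, CO2Me at C13, rings A/B, A/C, B/C and B/D cis-fused, rings C/D trans-fused | C/C=C/CCCCCCC[C@@H]1[C@H]2C=C[C@@H]3[C@@H]4[C@H]2[C@H]1C[C@H]4C=C[C@H]3C(=O)OC | target

## Summary

Total step count: 17. Longest linear sequence: 15 steps (5 to 27, steps 3–17); steps 1–2 make fragment 1.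

Steps most likely to fail:

1. Step 12. The catalyst may discriminate the enone faces poorly, because the carbonyl lies inside the tether, or the strong Lewis acid may shift the C2 hydrogens into conjugation or cleave the vinylsilane before cycloaddition. The fallback sets out from 19 and cyclises it under neutral thermal conditions (toluene, 60 °C, 2,6-di-tert-butyl-4-methylphenol). This should give the endo adduct as the racemate, that is 20 together with the enantiomer of 20 F1, which is removed by preparative chromatography on a chiral stationary phase. The route is rejoined at 20.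

2. Step 17. The triplet 1,4-biradical may close at the remote allyl terminus C4 (formal [4+2]) or decay without bond formation. The fallback sets out from 26 and replaces the photochemical route by a thermal iron-catalysed [2π+2π] cycloaddition with (iPrPDI)Fe(N2)2 (iPrPDI = 2,6-bis[1-(2,6-diisopropylphenylimino)ethyl]pyridine; 10 mol %, benzene, 25–45 °C). This passes through a metallacyclopentane and reductive elimination, and so cannot give the [4+2] isomer. It comes back to the route at 27 and makes no new compound (F0).

3. Step 14. Substitution may be slow because the C11–Si bond must become pseudoaxial (syn-axial to C7), which would let the isocyanate attack the dienyl triflate or the chain alkenes instead. The fallback sets out from 21 and uses a Hosomi–Sakurai reaction with HC(OMe)3 and catalytic Me3SiOTf (CH2Cl2, −78 °C), a more selective oxocarbenium electrophile with the same anti-SE2' course. This should give the dimethyl acetal F2. Mild hydrolysis (pyridinium p-toluenesulfonate, acetone–H2O) gives the aldehyde F3. Pinnick oxidation (NaClO2, NaH2PO4, 2-methylbut-2-ene, t-BuOH–H2O) gives the carboxylic acid F4. Esterification with Me3SiCHN2 in MeOH–toluene returns to the route at 25.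

Further compounds

F1 | step 12 | enantiomer of 20 | C/C=C/CCCCCCC/C=C/C[C@@H]1[C@@H]([Si](C)(C)C)C=C[C@H]2C=CCC(=O)[C@@H]12
F2 | step 14 | 8-(dimethoxymethyl)-5-[(2E,11E)-trideca-2,11-dien-1-yl]-4a,5,8,8a-tetrahydronaphthalen-1-yl trifluoromethanesulfonate (dimethyl acetal) | C/C=C/CCCCCCC/C=C/C[C@H]1C=C[C@@H](C(OC)OC)[C@@H]2C=CC=C(OS(=O)(=O)C(F)(F)F)[C@H]12
F3 | step 14 | 4-[(2E,11E)-trideca-2,11-dien-1-yl]-5-(trifluoromethanesulfonyloxy)-1,4,4a,8a-tetrahydronaphthalene-1-carbaldehyde | C/C=C/CCCCCCC/C=C/C[C@H]1C=C[C@@H](C=O)[C@@H]2C=CC=C(OS(=O)(=O)C(F)(F)F)[C@H]12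
F4 | step 14 | 4-[(2E,11E)-trideca-2,11-dien-1-yl]-5-(trifluoromethanesulfonyloxy)-1,4,4a,8a-tetrahydronaphthalene-1-carboxylic acid | C/C=C/CCCCCCC/C=C/C[C@H]1C=C[C@@H](C(=O)O)[C@@H]2C=CC=C(OS(=O)(=O)C(F)(F)F)[C@H]12
F0 | step 17 | none | none
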